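**Retrosynthetic overview**
1. Calycopterin ⇐ its 4'-O-benzyl 5-O-methyl ether: one BCl3 operation removes the benzyl group and, through chelation to the C4 carbonyl, only the peri 5-OMe.
2. The 3-OMe ⇐ a 3-iodoflavone, by copper-catalysed C–O coupling with methanol.
3. Key step: ring C (the pyranone, the only ring built; rings A and B are bought as benzenes) ⇐ ICl-induced demethylative 6-endo cyclisation of a pentamethoxyphenyl aryl ynone. The C2v-symmetric ring A makes both ortho-OMe groups equivalent, so no o-hydroxyacetophenone, chalcone or 1,3-diketone is needed.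
4. Ynone ⇐ (pentamethoxyphenyl)lithium + the Weinreb ynamide of 4-benzyloxyphenylacetylene.
5. Pentamethoxybenzene ⇐ 1,2,3,5-tetramethoxybenzene by lithiation–boration–oxidation, then O-methylation.

Assumption: the target has no stereocentre or stereogenic axis, so it is achiral; no stereocontrol is needed and the SMILES carry no stereodescriptors.
Convention: adducts that only wait for aqueous work-up (boron chelates, the tetrahedral adduct of the Weinreb amide) are not counted as separate compounds.

**Route**

Step 1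
Reactants: 1 1,2,3,5-tetramethoxybenzene
Product: 4 2,3,4,6-tetramethoxyphenol, via (2,3,4,6-tetramethoxyphenyl)lithium 2 (not isolated), via lithium aryltrimethoxyborate 3 (not isolated)
Conditions: n-BuLi (1.1 equiv), THF, 0 °C to rt; B(OMe)3, −78 °C to rt; AcOH, 30% aq. H2O2, 0 °C to rt
Reagents that add atoms: hydrogen peroxide, OO
Why: Directed ortho-metalation puts lithium on the C–H flanked by two OMe groups (the two such positions of 1 are symmetry-equivalent), and borate trapping followed by peroxide oxidation (aryl 1,2-shift from boron to oxygen) turns C–Li into C–OH.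

Step 2
Reactants: 4 2,3,4,6-tetramethoxyphenol
Product: 5 pentamethoxybenzene
Conditions: MeI (1.5 equiv), K2CO3 (2 equiv), acetone, reflux, under N2
Reagents that add atoms: iodomethane, CI
Why: Williamson ether synthesis (SN2 O-methylation of the phenoxide), run under nitrogen because the electron-rich phenol is air-sensitive.

Step 3
Reactants: 6 1-(benzyloxy)-4-ethynylbenzene; 7 N-methoxy-N-methylcarbamoyl chloride
Product: 9 3-[4-(benzyloxy)phenyl]-N-methoxy-N-methylprop-2-ynamide, via lithium (4-benzyloxyphenyl)acetylide 8 (not isolated)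
Conditions: n-BuLi (1.05 equiv), THF, −78 °C; then 7 (1.1 equiv), −78 to 0 °C
Reagents that add atoms: none
Why: Nucleophilic acyl substitution of the lithium acetylide on the carbamoyl chloride, where chloride is the only leaving group and the resulting Weinreb amide does not react further with acetylide at low temperature.

Step 4
Reactants: 5 pentamethoxybenzene; 9 3-[4-(benzyloxy)phenyl]-N-methoxy-N-methylprop-2-ynamide
Product: 11 3-[4-(benzyloxy)phenyl]-1-(pentamethoxyphenyl)prop-2-yn-1-one, via (pentamethoxyphenyl)lithium 10 (not isolated)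
Conditions: 5 (1.2 equiv), n-BuLi (1.1 equiv), THF, 0 °C to rt, 1.5 h; then 9 (1.0 equiv), −78 to −20 °C; inverse quench into cold 1 M HCl
Reagents that add atoms: none
Why: Directed ortho-lithiation at the single ring C–H of 5 followed by a Weinreb ketone synthesis, in which the N-methoxy-N-methylamide stops the 1,2-addition at the ketone stage and the inverse acidic quench protonates the released amine before it can add to the ynone.

Step 5
Reactants: 11 3-[4-(benzyloxy)phenyl]-1-(pentamethoxyphenyl)prop-2-yn-1-one
Product: 12 2-[4-(benzyloxy)phenyl]-3-iodo-5,6,7,8-tetramethoxy-4H-chromen-4-one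
Conditions: ICl (1.5 equiv), CH2Cl2, −78 °C, 30 min; aq. Na2S2O3
Reagents that add atoms: iodine monochloride, ClI
Why: Larock iodocyclisation: iodonium adds to the alkyne carbon next to the carbonyl, the positive charge at the other carbon is stabilised by the 4-benzyloxyphenyl group, an ortho-OMe oxygen closes 6-endo-dig and chloride removes the oxonium methyl as MeCl. Both ortho-OMe groups are equivalent and ring A has no C–H to iodinate, so a single flavone results.

Step 6
Reactants: 12 2-[4-(benzyloxy)phenyl]-3-iodo-5,6,7,8-tetramethoxy-4H-chromen-4-one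
Product: 13 2-[4-(benzyloxy)phenyl]-3,5,6,7,8-pentamethoxy-4H-chromen-4-one
Conditions: CuI (10 mol%), 3,4,7,8-tetramethyl-1,10-phenanthroline (20 mol%), Cs2CO3 (2 equiv), MeOH/toluene 1:2, 80 °C, sealed tube, degassed
Reagents that add atoms: methanol, CO
Why: Ullmann-type copper-catalysed C–O coupling under the conditions established for aryl and vinyl iodides with aliphatic alcohols, here extended to the C3 iodide of an α-iodoenone, which is the untested part; the weak carbonate base keeps free methoxide low so conjugate attack at C2 and ring opening stay slow.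

Step 7
Reactants: 13 2-[4-(benzyloxy)phenyl]-3,5,6,7,8-pentamethoxy-4H-chromen-4-one
Product: 14 calycopterin (5-hydroxy-2-(4-hydroxyphenyl)-3,6,7,8-tetramethoxy-4H-chromen-4-one)
Conditions: BCl3 (1 M in CH2Cl2, 5 equiv), C6HMe5 (3 equiv), CH2Cl2, −78 °C to 0 °C; MeOH, then 1 M HCl work-up
Reagents that add atoms: none
Why: Lewis-acid ether cleavage: BCl3 with pentamethylbenzene as Friedel–Crafts benzyl-cation trap removes the aryl benzyl ether at −78 °C, and on warming boron held by the C4 carbonyl cleaves only the peri 5-OMe through a six-membered chelate, leaving the 3-, 6-, 7- and 8-OMe groups.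

**Compound list**
1 | 1,2,3,5-tetramethoxybenzene | COc1cc(OC)c(OC)c(OC)c1 | starting material
2 | (2,3,4,6-tetramethoxyphenyl)lithium | [Li]c1c(OC)cc(OC)c(OC)c1OC | intermediate
3 | lithium trimethoxy(2,3,4,6-tetramethoxyphenyl)borate | [Li+].CO[B-](OC)(OC)c1c(OC)cc(OC)c(OC)c1OC | intermediate
4 | 2,3,4,6-tetramethoxyphenol | COc1cc(OC)c(OC)c(OC)c1O | intermediate
5 | pentamethoxybenzene | COc1cc(OC)c(OC)c(OC)c1OC | intermediate
6 | 1-(benzyloxy)-4-ethynylbenzene | C#Cc1ccc(OCc2ccccc2)cc1 | starting material
7 | N-methoxy-N-methylcarbamoyl chloride | CON(C)C(=O)Cl | starting material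
8 | lithium (4-benzyloxyphenyl)acetylide | [Li]C#Cc1ccc(OCc2ccccc2)cc1 | intermediate
9 | 3-[4-(benzyloxy)phenyl]-N-methoxy-N-methylprop-2-ynamide | CON(C)C(=O)C#Cc1ccc(OCc2ccccc2)cc1 | intermediate
10 | (pentamethoxyphenyl)lithium | [Li]c1c(OC)c(OC)c(OC)c(OC)c1OC | intermediate
11 | 3-[4-(benzyloxy)phenyl]-1-(pentamethoxyphenyl)prop-2-yn-1-one | COc1c(OC)c(OC)c(C(=O)C#Cc2ccc(OCc3ccccc3)cc2)c(OC)c1OC | intermediate
12 | 2-[4-(benzyloxy)phenyl]-3-iodo-5,6,7,8-tetramethoxy-4H-chromen-4-one | COc1c(OC)c(OC)c2c(=O)c(I)c(-c3ccc(OCc4ccccc4)cc3)oc2c1OC | intermediate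
13 | 2-[4-(benzyloxy)phenyl]-3,5,6,7,8-pentamethoxy-4H-chromen-4-one | COc1c(OC)c(OC)c2c(=O)c(OC)c(-c3ccc(OCc4ccccc4)cc3)oc2c1OC | intermediate
14 | calycopterin, 5-hydroxy-2-(4-hydroxyphenyl)-3,6,7,8-tetramethoxy-4H-chromen-4-one (achiral) | COc1c(OC)c(O)c2c(=O)c(OC)c(-c3ccc(O)cc3)oc2c1OC | target

**Totals**
Total step count: 7. Longest linear sequence: 6 (steps 1, 2, 4, 5, 6, 7); step 3 is a one-step side branch.

**Three steps most likely to fail**

Step 6 (C–O coupling on the 3-iodoflavone; possible deiodination or methoxide attack at C2). The fallback replaces C–I substitution by C3–H oxidation; it sets out from 12 and comes back at 13. Hydrodeiodination of 12 with Pd(PPh3)4 and HCO2Na in DMF at 80 °C gives 2-[4-(benzyloxy)phenyl]-5,6,7,8-tetramethoxy-4H-chromen-4-one F1. Dimethyldioxirane in acetone/CH2Cl2 at 0 °C epoxidises its C2=C3 bond to the racemic, necessarily cis-fused 1a-[4-(benzyloxy)phenyl]-3,4,5,6-tetramethoxy-1a,7a-dihydro-7H-oxireno[2,3-b]chromen-7-one F2. Catalytic TsOH opens this to the flavonol 2-[4-(benzyloxy)phenyl]-3-hydroxy-5,6,7,8-tetramethoxy-4H-chromen-4-one F3. MeI and K2CO3 in acetone then methylate the 3-OH to give 13.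

Step 5 (iodocyclisation; possible iodination of ring B or 5-exo closure). The fallback gives up the ynone and closes ring C by the classical acyl-transfer route; it sets out from 5 and comes back at 13, so steps 3 to 6 are replaced. Friedel–Crafts acylation of 5 with methoxyacetyl chloride and AlCl3 (Et2O, 0 °C to rt), which also cleaves the methyl ether ortho to the new ketone, gives 1-(2-hydroxy-3,4,5,6-tetramethoxyphenyl)-2-methoxyethan-1-one F4. Allan–Robinson condensation of F4 with 4-(benzyloxy)benzoic anhydride and potassium 4-(benzyloxy)benzoate (175 °C, then KOH, aqueous EtOH, reflux) builds the pyranone with the 3-OMe already in place and gives 13.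

Step 7 (one-flask double deprotection; possible over-demethylation at 6-OMe or 3-OMe, or C-benzylation). The fallback separates the two cleavages and uses hydrogenolysis instead of a Lewis acid for the benzyl group; it sets out from 13 and comes back at 14. Hydrogenolysis of 13 (H2 1 atm, Pd/C, EtOAc/MeOH, rt) gives 2-(4-hydroxyphenyl)-3,5,6,7,8-pentamethoxy-4H-chromen-4-one F5. Anhydrous AlCl3 in MeCN (rt to 60 °C, then dilute HCl) then cleaves only the chelated 5-OMe to give 14.

**Further compounds**
F1 | step 6 | 2-[4-(benzyloxy)phenyl]-5,6,7,8-tetramethoxy-4H-chromen-4-one | COc1c(OC)c(OC)c2c(=O)cc(-c3ccc(OCc4ccccc4)cc3)oc2c1OC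
F2 | step 6 | racemic cis-fused 1a-[4-(benzyloxy)phenyl]-3,4,5,6-tetramethoxy-1a,7a-dihydro-7H-oxireno[2,3-b]chromen-7-one | COc1c(OC)c(OC)c2C(=O)C3OC3(c3ccc(OCc4ccccc4)cc3)Oc2c1OC
F3 | step 6 | 2-[4-(benzyloxy)phenyl]-3-hydroxy-5,6,7,8-tetramethoxy-4H-chromen-4-one | COc1c(OC)c(OC)c2c(=O)c(O)c(-c3ccc(OCc4ccccc4)cc3)oc2c1OC
F4 | step 5 | 1-(2-hydroxy-3,4,5,6-tetramethoxyphenyl)-2-methoxyethan-1-one | COCC(=O)c1c(O)c(OC)c(OC)c(OC)c1OC
F5 | step 7 | 2-(4-hydroxyphenyl)-3,5,6,7,8-pentamethoxy-4H-chromen-4-one | COc1c(OC)c(OC)c2c(=O)c(OC)c(-c3ccc(O)cc3)oc2c1OC
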